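The constants used here belong to no real substance; the rest is arithmetic.

I decide to count turnovers of the monomer charge instead of following six species through time.

free monomer 1.0 M; initiator 67 mM; impurity 75 mM; time 12 min

    free monomer + initiator → living end + monomer in chains (k1 = 0.00105 M⁻¹ s⁻¹)
    free monomer + living end → monomer in chains + living end, rate k2*[living end]*[free monomer] (k2 = 0.794 M⁻¹ s⁻¹)
    initiator + impurity → spent initiator (k3 = 13.7 M⁻¹ s⁻¹)

- the average divides the monomer in chains by the number of chains begun, living and dead together
- run time (flask): 12 min

- average number of monomer units in a chain (chains begun, living or dead) at 12 min
- part of the free monomer that has reacted at 12 min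

I need the chains first. The impurity is charged above the initiator by 8.00 mM, and at the start it takes initiator 979 times as fast as free monomer does, so I reckon the initiator as the limiting reagent of that contest and the chains as what slips past the impurity. Dividing the initiation rate by the impurity rate and integrating, with free monomer held at its charge, I get

chains begun = 0.00105 M⁻¹ s⁻¹ × 1.0 M / 13.7 M⁻¹ s⁻¹ × ln(75 mM / 8.00 mM) = 0.172 mM

The half-life of the impurity by its step with the initiator, with the initiator held at its charge, is 0.76 s, short against 12 min, so I reckon these ends as working through the whole run, a pseudo-first-order loss of free monomer:

turnovers = 0.794 M⁻¹ s⁻¹ × 0.172 mM × 12 min = 0.0981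

This number, the turnovers of the charge, says how many charges of free monomer the living ends get through in the run at their starting pace. One minus its negative exponential gives 9.34% reacted. One number is not enough for the chain length, though: I must also divide the monomer reacted by the chains, which gives 543 units.

The forecast gives 541 units and 9.2% reacted, its living ends made to “propagate for nearly the full 12 min”.

The flask gives 542 units per chain and 9.21% reacted. In this flask the living end reads 1.70 × 10⁻⁴ M at 1.20 min and 1.70 × 10⁻⁴ M at 12.0 min. For a neighbour flask with the same charges, read at 20 min, I scale my turnovers to 0.164, which means 15.1% reacted and 877 units; that neighbour gave 14.9% and 877.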